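All runs are calculated on assumed constants, and the scatter is random.

I began with a count of reagent. I took each product to use one partner, so every bit of solid reagent charged had to end as solid, as partner, as product or as some loss. For the asked flask the yardstick was 110%: the charge ceiling C, the solid charge divided by the two substrates charged together. Its solid exceeded the substrates by 0.0100 M, so on paper the substrates were the limiting reagent.

common to all: left-handed substrate 0.050 M; right-handed substrate 0.050 M
- Wednesday's: solid reagent 0.11 M; the very flask that is asked about, followed so far
- Tuesday's: solid reagent 0.22 M; run made earlier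
- flask: solid reagent 0.110 M; time 2.0 d

| run | time / h | left-handed product / % | right-handed product / % |
|---|---|---|---|
| Wednesday's | 1.50 | 0 | 0.1 |
| Wednesday's | 5.00 | 2.7 | 3.5 |
| Wednesday's | 8.00 | 5.3 | 2.1 |
| Wednesday's | 12.0 | 10.2 | 6.0 |
| Wednesday's | 20.0 | 18.7 | 11.6 |
| Wednesday's | 25.0 | 19.9 | 15.8 |
| Tuesday's | 3.00 | 1.0 | 0.6 |
| Tuesday's | 6.00 | 6.8 | 2.4 |
| Tuesday's | 10.0 | 8.7 | 5.8 |
| Tuesday's | 12.0 | 8.8 | 5.9 |
| Tuesday's | 15.0 | 13.0 | 8.1 |
| Tuesday's | 20.0 | 16.6 | 10.7 |

(scatter of a reading: 1 percentage point)

1. excess of left-handed product over right-handed product in the product at 2.5 h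
2. excess of left-handed product over right-handed product in the product at 2.0 d
3. part of the left-handed substrate and right-handed substrate charged together that has reacted at 2.0 d

The first setting was the solid charge. By hand, more solid should have given more product. Tuesday's run, with twice the solid, did not show that at the one time the two share late in their courses. At 20.0 h, Wednesday's run, with C at 110%, read 30.3% of product, and Tuesday's run, with C at 220%, read 27.3%. Turned down by hand, C falls and should become the cap.

The second setting was time. Wednesday's run rose from 16.2% at 12.0 h to 35.7% at 25.0 h. I carried that straight line on to 2.0 d and got 70.2%, which stayed below C.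

The forecast gave a product excess of 27% at 2.5 h and of 18% at 2.0 d, with 58% reacted, a conversion lower than mine. Its ground for the runs was that “doubling the solid changes nothing”.

The asked flask gave a product excess of 25.2% at 2.5 h and of 17.0% at 2.0 d, with 64.2% reacted, which is 6.2 percentage points above the forecast.

    partner + left-handed substrate → left-handed product (k = 0.00220 M⁻¹ s⁻¹)
    solid reagent ⇌ partner, rate k2*(cs2 - [partner]) while solid is left; crystals form when [partner] > cs2 (solubility = 19.0 mM, k = 3.30 × 10⁻⁵ s⁻¹)
    partner → decomposed reagent (k = 3.40 × 10⁻⁵ s⁻¹)
    partner + right-handed substrate → right-handed product (k = 0.00130 M⁻¹ s⁻¹)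
    left-handed product ⇌ right-handed product (k = 2.40 × 10⁻⁶ s⁻¹)
    left-handed substrate ⇌ right-handed substrate (k = 3.80 × 10⁻⁴ s⁻¹)

At 2.00 d the asked flask still held 19.1% of its solid reagent, and 0.0200 M of decomposed reagent had formed. The neighbour charged with 0.028 M of solid reagent had C at 28.0% and had 22.9% reacted at 2.00 d. Taking its 0.00506 M of decomposed reagent off its solid charge leaves 22.9% on the same scale, with its solid reagent at 0% and its partner at 3.77 × 10⁻¹² M.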